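Readings and results were computed with constants of no real substance; the scatter is artificial.

**The flask.** This closed, stirred vessel holds substrate, free catalyst and solid reagent, with none of the solid in solution at the start.

all flasks: substrate 19 mM; free catalyst 0.47 mM

| run | solid reagent | remark | time |
|---|---|---|---|
| delta | 17 mM | run made earlier |  |
| alpha | 68 mM | run made earlier |  |
| flask | 34.2 mM |  | 30 min |

| run | time / min | substrate / % | target / % |
|---|---|---|---|
| delta | 8.00 | 84 | 15 |
| delta | 15.0 | 68 | 27 |
| delta | 20.0 | 63 | 36 |
| delta | 30.0 | 42 | 55 |
| delta | 40.0 | 31 | 66 |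
| alpha | 3.00 | 96 | 8 |
| alpha | 10.0 | 80 | 20 |
| alpha | 15.0 | 67 | 32 |
| alpha | 25.0 | 51 | 49 |
| alpha | 40.0 | 28 | 72 |

(standard deviation of a reading: 2 percentage points)

- solid, in amounts per volume of the solution: solid reagent
- at the start none of the solid reagent is in solution

- amount of substrate in percent of the substrate charged, at 6.0 min, 15 min and 30 min

**Our rule.** In this flask the substrate, at 19 mM, is the limiting reagent, below the 34.2 mM of solid, so we keep its balance: what is left equals the charge minus v times the time. The alpha run at 25.0 min gives a reading of 0.372 mM min⁻¹ for v, the substrate draw, meaning the substrate consumed per minute along a straight line from the start. For this flask we therefore expect 88.2 %, 70.6 % and 41.3 % of the substrate.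

**Don't touch.** Leave the solid alone. Delta and alpha read 68 % and 67 % at 15.0 min, a gap within one standard deviation, although their solid charges were 17 mM and 68 mM.

**The forecast.** It gives 88 %, 68 % and 43 %, since “its solid will not run out, so it should follow the same curve”. At 15 min it stands below our line.

**The result.** The flask gives 86.6 %, 68.5 % and 42.1 %.

    substrate + free catalyst → catalyst intermediate A (k = 3.50 M⁻¹ s⁻¹)
    catalyst intermediate A ⇌ catalyst intermediate B (K = 2.30, k = 0.0850 s⁻¹)
    coupling partner + catalyst intermediate B → catalyst intermediate C (k = 10.0 M⁻¹ s⁻¹)
    catalyst intermediate C → catalyst intermediate D (k = 0.0610 s⁻¹)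
    catalyst intermediate D ⇌ by-product + catalyst intermediate E (K = 0.0580 M, k = 2.20 s⁻¹)
    catalyst intermediate E → free catalyst + target (k = 0.0650 s⁻¹)
    substrate + catalyst intermediate E → spent catalyst (k = 0.00460 M⁻¹ s⁻¹)
    solid reagent ⇌ coupling partner, rate k8*(cs8 - [coupling partner]) while solid is left; crystals form when [coupling partner] > cs8 (solubility = 17.0 mM, k = 0.0210 s⁻¹)

**The draw.** At 30.0 min this flask still held solid reagent at 19.2 % of its charge, with coupling partner at 16.8 mM, against 16.3 mM at 3.00 min. Its own draw to that time comes to 0.367 mM min⁻¹, beside the 0.372 mM min⁻¹ read from alpha. With twice the solid reagent and all else unchanged, the balance with v gives 41.3 % at 30 min, and that flask held 42.1 %.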